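**Retrosynthetic overview**

1. Numbering: C1 (lactone C=O) to C12 (CH3). Ring A is the tetrahydrofuran O/C4/C5/C6/C7; ring B is the δ-lactone C1/C2/C3/C4/C5/O.
2. Feature: on ring A the four substituents C3 (on C4), lactone O (on C5), OH (on C6) and C8 (on C7) are all cis. Ring A with C3 and C8 is therefore a concealed meso unit, the ring-opened endo furan/vinylene carbonate adduct 3 (its alkene carbons are C3 and C8, its carbonate carbon is the future C1).
3. Disconnections: C3–OH from the C3 ketone (hydride on the convex face); C1–C2 by Claisen acylation of the C2 enolate with the C5/C6 carbonate (closes ring B); C3=O by Wacker oxidation of the C4 vinyl group; C8=C9 and C3=C2 by desymmetrising ring-opening cross-metathesis of 3 with side-chain alkene 10; 10 from methyl (R)-lactate.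
4. Ring order: oxanorbornene by Diels–Alder reaction (step 1), ring A released (step 8), ring B closed (step 10).

Key step: step 8

Assumption: the carbene ligand L* in step 8 is taken as the enantiomer whose preference reinforces that of enantiopure alkene 10.

**Route**

Step 1
Reactants: 1 furan; 2 vinylene carbonate
Product: 3 meso endo adduct, endo-cis-7-oxabicyclo[2.2.1]hept-5-ene-2,3-diyl carbonate (both carbonate oxygens on the face of the C=C bridge)
Conditions: furan (excess, neat), sealed tube, 125 °C, 18 h; endo isomer separated from the exo isomer by crystallisation and chromatography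
Reagents that add atoms: none
Why: Thermal Diels–Alder cycloaddition of the cis dienophile delivers the carbonate cis-fused and, in the endo adduct, syn to the alkene bridge, which fixes the later all-cis relationship of C4–C7; the exo adduct, also meso, is discarded.

Step 2
Reactants: 4 methyl (R)-lactate
Product: 5 methyl (R)-2-[(tert-butyldiphenylsilyl)oxy]propanoate
Conditions: t-BuPh2SiCl, imidazole, DMF, 23 °C
Reagents that add atoms: tert-butyl(chloro)diphenylsilane, CC(C)(C)[Si](Cl)(c1ccccc1)c1ccccc1
Why: Imidazole-promoted O-silylation of a secondary alcohol installs a bulky, non-chelating group without touching the stereocentre (future C11).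

Step 3
Reactants: 5 methyl (R)-2-[(tert-butyldiphenylsilyl)oxy]propanoate
Product: 6 (R)-2-[(tert-butyldiphenylsilyl)oxy]propanal
Conditions: i-Bu2AlH (1.1 equiv), CH2Cl2, −78 °C; aqueous potassium sodium tartrate; used crude
Reagents that add atoms: none
Why: Partial ester reduction with a dialkylaluminium hydride stops at the aldehyde because the tetrahedral aluminium hemiacetal persists at −78 °C, and the α-silyloxy aldehyde should not epimerise if used at once.

Step 4
Reactants: 6 (R)-2-[(tert-butyldiphenylsilyl)oxy]propanal
Product: 7 (3S,4R)-4-[(tert-butyldiphenylsilyl)oxy]pent-1-en-3-ol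
Conditions: CH2=CHMgBr, THF, −78 °C; aqueous NH4Cl; minor syn epimer removed by chromatography (here or after step 5)
Reagents that add atoms: vinylmagnesium bromide, C=C[Mg]Br
Why: Grignard addition under Felkin–Anh (non-chelation) control, with the poorly coordinating silyl ether antiperiplanar to the incoming vinyl group, should favour the 3,4-anti alcohol and so set C10 as S.

Step 5
Reactants: 7 (3S,4R)-4-[(tert-butyldiphenylsilyl)oxy]pent-1-en-3-ol
Product: 8 (3S,4R)-4-[(tert-butyldiphenylsilyl)oxy]pent-1-en-3-yl benzoate
Conditions: BzCl, pyridine, DMAP (cat.), CH2Cl2, 0 to 23 °C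
Reagents that add atoms: benzoyl chloride, O=C(Cl)c1ccccc1
Why: Nucleophile-catalysed acylation of the allylic alcohol places the C10 benzoate while the C11 oxygen is still masked.

Step 6
Reactants: 8 (3S,4R)-4-[(tert-butyldiphenylsilyl)oxy]pent-1-en-3-yl benzoate
Product: 9 (3S,4R)-4-hydroxypent-1-en-3-yl benzoate
Conditions: HF·pyridine, THF/pyridine, 0 to 23 °C
Reagents that add atoms: none
Why: Fluoride-driven Si–O cleavage in a weakly acidic medium frees the C11 hydroxyl without generating an alkoxide, so 1,2-benzoyl migration should not occur.

Step 7
Reactants: 9 (3S,4R)-4-hydroxypent-1-en-3-yl benzoate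
Product: 10 (3S,4R)-4-acetoxypent-1-en-3-yl benzoate (side-chain alkene, C9–C12)
Conditions: Ac2O, pyridine, DMAP (cat.), CH2Cl2, 0 °C
Reagents that add atoms: acetic anhydride, CC(=O)OC(C)=O
Why: Fast DMAP-catalysed acetylation of the free secondary alcohol outruns acyl migration and completes the differentiated diester.

Step 8
Reactants: 3 meso endo oxanorbornene carbonate; 10 (3S,4R)-4-acetoxypent-1-en-3-yl benzoate
Product: 11 all-cis tetrahydrofuran carbonate with C4 vinyl group and complete (E) side chain, (1E,3S,4R)-4-acetoxy-1-[(3aR,4S,6R,6aS)-2-oxo-6-vinyltetrahydrofuro[3,4-d][1,3]dioxol-4-yl]pent-1-en-3-yl benzoate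
Conditions: RuCl2(=CHPh)(PCy3)(L*) (5 mol%), L* = trans-1,3-bis(2-isopropylphenyl)-4,5-diphenylimidazolin-2-ylidene (the matched enantiomer, leading to 11), 10 (3 equiv), CH2Cl2, 25–40 °C, slow addition of 3; excess 10 recovered
Reagents that add atoms: none
Why: Olefin metathesis in the ring-opening cross-metathesis mode: the propagating ruthenium alkylidene adds [2+2] to the strained C3=C8 bond of 3 from the exo (oxygen-bridge) face, which the endo carbonate leaves open, the ruthenacyclobutane cycloreverts with release of strain, and the ring-opened alkylidene is turned over by the terminal alkene of 10, so that one terminus becomes the C8=C9 alkene and the other the C3=C2 vinyl group with every atom of both partners retained. The closest known reaction type is the asymmetric ring-opening cross-metathesis of meso norbornenes and 7-oxanorbornenes with terminal alkenes under chiral ruthenium carbene catalysis. No ring is closed; ring A, already present in the bicycle, is set free. The all-cis relative configuration of C4–C7 comes from the endo adduct, and their absolute sense is fixed by which enantiotopic alkene carbon receives the side chain, which is governed by the tilted N-aryl groups of L* (geared by the 4,5-diphenyl backbone) acting together with the C10/C11 centres of the alkylidene derived from 10. The step needs site selectivity (C8 over C3; because 10 is one enantiomer, the wrong-site product is a diastereomer and separable), E geometry (favoured because branched C10 and ring carbon C7 avoid a cis relationship in the metallacycle and the doubly branched product alkene is too hindered for secondary metathesis) and cross-coupling over ring-opening polymerisation (secured by the strain of 3, the excess of 10 and slow addition of 3).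

Step 9
Reactants: 11 all-cis tetrahydrofuran carbonate with C4 vinyl group
Product: 12 C3 methyl ketone, (1E,3S,4R)-4-acetoxy-1-[(3aR,4S,6S,6aR)-6-acetyl-2-oxotetrahydrofuro[3,4-d][1,3]dioxol-4-yl]pent-1-en-3-yl benzoate
Conditions: PdCl2(Quinox) (5 mol%; Quinox = 2-(4,5-dihydrooxazol-2-yl)quinoline), AgSbF6 (12 mol%), 70% aqueous t-BuOOH, CH2Cl2, 0 to 23 °C
Reagents that add atoms: tert-butyl hydroperoxide, CC(C)(C)OO
Why: Tsuji–Wacker-type oxidation with a cationic divalent palladium–Quinox catalyst and hydroperoxide as oxygen donor is the variant that gives methyl ketones from allylic ethers, and the monosubstituted C3=C2 alkene should react well before the hindered, electron-poor C8=C9 alkene under conditions too mild to epimerise C4.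

Step 10
Reactants: 12 C3 methyl ketone
Product: 14 β-keto δ-lactone with free C6–OH (ring B closed), via C2 lithium enolate 13 (not isolated)
Conditions: LiN(SiMe3)2 (2.1 equiv), THF, −78 to −40 °C; AcOH, −78 °C
Reagents that add atoms: none
Why: Intramolecular Claisen (Dieckmann-type) acylation, in which kinetic deprotonation at the methyl group (more acidic than the acetate, less hindered than C4–H) gives an enolate that attacks the cis-disposed carbonate carbonyl in a 6-(enolendo)-exo-trig closure, the tetrahedral intermediate expelling the C6 alkoxide to leave the six-membered lactone as its stabilised enolate, which drives the reaction and creates no new stereocentre.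

Step 11
Reactants: 14 β-keto δ-lactone
Product: 15 target, CNP0230210.1
Conditions: t-BuNH2·BH3 (1.5 equiv), citric acid (1 equiv), MeOH/THF, 0 °C
Reagents that add atoms: none
Why: Ketone reduction by an amine–borane in a weakly acidic medium that keeps the β-keto lactone un-ionised should deliver hydride to C3 from the convex face of the cis-fused bicycle (the H4/H5 face, anti to the C4–O bond), the concave face being screened by ring A, the C6 hydroxyl and the C7 side chain, which sets C3 as R with its hydroxyl cis to the ring oxygen on C4.

**Compound list**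

1 | furan | c1ccoc1 | starting material
2 | vinylene carbonate | O=C1OC=CO1 | starting material
3 | meso endo-cis-7-oxabicyclo[2.2.1]hept-5-ene-2,3-diyl carbonate | C1=C[C@@H]2O[C@H]1[C@@H]3OC(=O)O[C@H]23 | intermediate
4 | methyl (R)-lactate | C[C@@H](O)C(=O)OC | starting material
5 | methyl (R)-2-[(tert-butyldiphenylsilyl)oxy]propanoate | C[C@@H](O[Si](c1ccccc1)(c1ccccc1)C(C)(C)C)C(=O)OC | intermediate
6 | (R)-2-[(tert-butyldiphenylsilyl)oxy]propanal | C[C@@H](O[Si](c1ccccc1)(c1ccccc1)C(C)(C)C)C=O | intermediate
7 | (3S,4R)-4-[(tert-butyldiphenylsilyl)oxy]pent-1-en-3-ol | C[C@@H](O[Si](c1ccccc1)(c1ccccc1)C(C)(C)C)[C@@H](O)C=C | intermediate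
8 | (3S,4R)-4-[(tert-butyldiphenylsilyl)oxy]pent-1-en-3-yl benzoate | C[C@@H](O[Si](c1ccccc1)(c1ccccc1)C(C)(C)C)[C@@H](OC(=O)c1ccccc1)C=C | intermediate
9 | (3S,4R)-4-hydroxypent-1-en-3-yl benzoate | C[C@@H](O)[C@@H](OC(=O)c1ccccc1)C=C | intermediate
10 | (3S,4R)-4-acetoxypent-1-en-3-yl benzoate | CC(=O)O[C@H](C)[C@H](C=C)OC(=O)c1ccccc1 | intermediate
11 | (1E,3S,4R)-4-acetoxy-1-[(3aR,4S,6R,6aS)-2-oxo-6-vinyltetrahydrofuro[3,4-d][1,3]dioxol-4-yl]pent-1-en-3-yl benzoate (ring substituents all cis) | CC(=O)O[C@H](C)[C@H](/C=C/[C@@H]1O[C@H](C=C)[C@@H]2OC(=O)O[C@H]12)OC(=O)c3ccccc3 | intermediate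
12 | (1E,3S,4R)-4-acetoxy-1-[(3aR,4S,6S,6aR)-6-acetyl-2-oxotetrahydrofuro[3,4-d][1,3]dioxol-4-yl]pent-1-en-3-yl benzoate (ring substituents all cis) | CC(=O)O[C@H](C)[C@H](/C=C/[C@@H]1O[C@H](C(C)=O)[C@@H]2OC(=O)O[C@H]12)OC(=O)c3ccccc3 | intermediate
13 | C2 lithium enolate of 12 (lithium 1-substituted ethen-1-olate at C3) | CC(=O)O[C@H](C)[C@H](/C=C/[C@@H]1O[C@H](C(=C)O[Li])[C@@H]2OC(=O)O[C@H]12)OC(=O)c3ccccc3 | intermediate
14 | (1E,3S,4R)-4-acetoxy-1-[(2S,3R,3aR,7aS)-3-hydroxy-5,7-dioxohexahydro-2H-furo[3,2-b]pyran-2-yl]pent-1-en-3-yl benzoate | CC(=O)O[C@H](C)[C@H](/C=C/[C@@H]1O[C@H]2[C@H](OC(=O)CC2=O)[C@@H]1O)OC(=O)c1ccccc1 | intermediate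
15 | (1E,3S,4R)-4-acetoxy-1-[(2S,3R,3aR,7R,7aR)-3,7-dihydroxy-5-oxohexahydro-2H-furo[3,2-b]pyran-2-yl]pent-1-en-3-yl benzoate (CNP0230210.1) | CC(=O)O[C@H](C)[C@H](/C=C/[C@@H]1O[C@H]2[C@H](OC(=O)C[C@H]2O)[C@@H]1O)OC(=O)c1ccccc1 | target

**Step count**

Total: 11 steps (step 1; steps 2–7; steps 8–11). Longest linear sequence: 10 steps (4 to 15, steps 2–11).

**Steps most likely to fail**

Step 8. The catalyst may discriminate poorly between the two enantiotopic alkene termini when paired with the chiral alkylidene from 10, the new alkene may form with mixed geometry, and ring-opening oligomerisation may compete. Fallback, setting out from 3 and 10 and returning at 11: catalyst control is given up and the fact that 10 is enantiopure is used instead. Ring-opening cross-metathesis with the achiral second-generation Hoveyda–Grubbs catalyst RuCl2(=CH-C6H4-2-O-i-Pr)(H2IMes) (H2IMes = 1,3-dimesitylimidazolin-2-ylidene; CH2Cl2, 40 °C, excess 10, slow addition of 3) should give 11 together with the wrong-terminus diastereomer of 11 F1. The two are diastereomers, not enantiomers, and are separated by chromatography or preparative HPLC, which also removes any Z isomer.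

Step 10. Proton transfer may move the enolate to C4, followed by β-elimination of the carbonate, and the excess amide base may enolise the acetate before ring closure is complete. Fallback, setting out from 12 and returning at 14: the enolate is made regiospecifically and in non-basic form. Internal-quench silylation (LiN(SiMe3)2 added to 12 and Me3SiCl, THF, −78 °C) should give the C2 trimethylsilyl enol ether of 12 F2. TiCl4 (CH2Cl2, −78 °C) then exchanges silicon for titanium to give the trichlorotitanium enolate of 12 F3. This acylates at the titanium-activated carbonate carbonyl in a titanium-mediated Dieckmann-type condensation, and aqueous work-up gives 14.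

Step 11. Ionisation or enolisation of the β-keto lactone may suppress reduction, and hydride may be guided to the concave face by the C6 hydroxyl, giving the C3 epimer. Fallback, setting out from 14 and returning at 15: substrate control is replaced by catalyst control. Asymmetric transfer hydrogenation with RuCl(p-cymene)(TsDPEN) (whichever enantiomer reinforces convex-face delivery) in HCO2H/Et3N (5:2), CH2Cl2, 25 °C, operates in an acidic medium on the un-ionised keto form and leaves the alkene and both esters untouched. No new compound arises on this path (F0).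

**Further compounds**

F1 | step 8 | wrong-terminus diastereomer of 11 (side chain on the other alkene carbon, all four ring centres inverted) | CC(=O)O[C@H](C)[C@H](/C=C/[C@H]1O[C@@H](C=C)[C@H]2OC(=O)O[C@@H]12)OC(=O)c3ccccc3
F2 | step 10 | C2 trimethylsilyl enol ether of 12 | CC(=O)O[C@H](C)[C@H](/C=C/[C@@H]1O[C@H](C(=C)O[Si](C)(C)C)[C@@H]2OC(=O)O[C@H]12)OC(=O)c3ccccc3
F3 | step 10 | trichlorotitanium enolate of 12 | CC(=O)O[C@H](C)[C@H](/C=C/[C@@H]1O[C@H](C(=C)O[Ti](Cl)(Cl)Cl)[C@@H]2OC(=O)O[C@H]12)OC(=O)c3ccccc3
F0 | step 11 | none | none
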